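## Retrosynthetic overview
1. Cut C1′–C2′ of the geranyl chain (B-alkyl Suzuki coupling). This leads back to a 7-methylidene bicycle and an (E)-vinyl iodide. Hydroboration from the exo face puts the chain endo and sets C7.
2. Cut C1–C9 and C2–C3 together. Both carbocycles close in one flask, ring B first and ring A second, from an open chain attached to a 3,3-disubstituted 6-aryl-pyran-2,4-dione. That heterocycle already holds C3, C4, C5, C9 and the aroyl group.
3. Cut C5–C6 by enantioselective allylic alkylation of a 3-prenyl-4-hydroxy-6-aryl-2-pyrone with a 5-methylidene δ-lactone. This sets C5, which later controls C1 and C7.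
4. The lactone comes from an orthoester Claisen on 2-isopropylidenepropane-1,3-diol (C1–C8 bond), then C1 prenylation. The pyrone comes from an acetoacetate dianion and methyl 3-hydroxybenzoate.
5. The vinyl iodide comes from 6-methylhept-5-en-2-one by alkyne formation, carboalumination and iodination.

**Numbering.** C1–C9 are the bicyclo[3.3.1]nonane atoms of the target. C1 is next to CMe2 (C8), C5 is next to CH2 (C6), C7 bears geranyl, and C9 is the bridging ketone. C1′ is the first geranyl carbon.

**Target as read from the SMILES.** It is (1S,5S,7S) with a 2′E alkene. The geranyl group is endo, meaning cis to the C2–C3–C4 bridge and trans to both bridgehead prenyl groups.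

**Assumption.** One enantiomer of the ligand in step 6 is taken to give the S centre; both are equally available, and a pilot run shows which to use.

## Route

Step 1
Reactants: 1 diethyl 2-(propan-2-ylidene)propanedioate
Product: 2 2-(propan-2-ylidene)propane-1,3-diol
Conditions: iBu2AlH (4.5 equiv), CH2Cl2, −78 to 0 °C; aq potassium sodium tartrate
Reagents that add atoms: none
Why: Exhaustive 1,2-reduction of both conjugated esters (ester-to-alcohol reduction) by the electrophilic hydride iBu2AlH, which leaves the tetrasubstituted C=C untouched; no stereocentre is formed.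

Step 2
Reactants: 2 2-(propan-2-ylidene)propane-1,3-diol; 3 trimethyl orthoacetate
Product: 6 4,4-dimethyl-5-methylideneoxan-2-one, via ketene acetal 4 (not isolated), via hydroxy ester 5 (not isolated)
Conditions: 3 (1.05 equiv), EtCO2H (5 mol %), xylenes, 140 °C, MeOH distilled off
Reagents that add atoms: trimethyl orthoacetate 3, COC(C)(OC)OC
Why: Johnson orthoester Claisen rearrangement in which the [3,3] shift of 4 forges the hindered C1–C8 bond at the CMe2 terminus and turns the old O–CH2 into the exocyclic methylene, after which the free OH of 5 lactonises (gem-dimethyl effect) before a second rearrangement can start because only one equivalent of 3 is present; no stereocentre is formed.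

Step 3
Reactants: 6 4,4-dimethyl-5-methylideneoxan-2-one; 7 prenyl bromide (1-bromo-3-methylbut-2-ene)
Product: 8 4,4-dimethyl-5-methylidene-3-(3-methylbut-2-enyl)oxan-2-one (racemic)
Conditions: LiN(iPr)2 (1.1 equiv), THF–DMPU, −78 °C; 7, −78 to −20 °C
Reagents that add atoms: prenyl bromide 7, CC(C)=CCBr
Why: Lactone enolate alkylation (SN2) with a reactive allylic bromide; the new centre (future C1) is deliberately racemic because enolisation erases it in step 7.

Step 4
Reactants: 9 methyl acetoacetate; 7 prenyl bromide
Product: 10 methyl 2-acetyl-5-methylhex-4-enoate (racemic)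
Conditions: K2CO3, acetone, reflux
Reagents that add atoms: prenyl bromide 7, CC(C)=CCBr
Why: Classical acetoacetic ester C-alkylation; the labile α-centre becomes sp2 in step 5.

Step 5
Reactants: 10 methyl 2-acetyl-5-methylhex-4-enoate; 11 methyl 3-hydroxybenzoate
Product: 13 4-hydroxy-6-(3-hydroxyphenyl)-3-(3-methylbut-2-enyl)-2H-pyran-2-one, via diketo ester 12 (not isolated)
Conditions: 10 (2 equiv, the second equivalent acts as base and is recovered), LiN(iPr)2 (4.1 equiv), THF, −78 to 0 °C; 11 pre-lithiated with LiN(iPr)2 (1.0 equiv), 0 °C to rt; cold 1 M HCl; then DBU (0.2 equiv), PhMe, reflux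
Reagents that add atoms: none
Why: γ-Acylation of a β-keto ester dianion (crossed Claisen condensation) followed by base-catalysed enol lactonisation of 12 to the 4-hydroxy-2-pyrone; the meta-phenoxide is not conjugated with the ester, so no protecting group is needed, and no stereocentre is formed.

Step 6
Reactants: 8 4,4-dimethyl-5-methylidene-3-(3-methylbut-2-enyl)oxan-2-one; 13 4-hydroxy-6-(3-hydroxyphenyl)-3-(3-methylbut-2-enyl)-2H-pyran-2-one
Product: 15 methyl 4-{[(3S)-6-(3-hydroxyphenyl)-3-(3-methylbut-2-enyl)-2,4-dioxo-3,4-dihydro-2H-pyran-3-yl]methyl}-3,3-dimethyl-2-(3-methylbut-2-enyl)pent-4-enoate (both epimers at the ester α-carbon), via carboxylic acid 14 (not isolated)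
Conditions: Pd2(dba)3·CHCl3 (2.5 mol %), DACH-phenyl Trost ligand (6 mol %, using the enantiomer that gives 3S), CH2Cl2, 0 °C, stopped at full conversion; evaporate; MeI (3 equiv), KHCO3 (2 equiv), DMF, rt
Reagents that add atoms: iodomethane, CI
Why: Proposed new method: Tsuji–Trost asymmetric allylic alkylation in which zerovalent palladium ionises the allylic C–O bond of 8 to a 2-substituted π-allyl carboxylate whose two CH2 termini are constitutionally equivalent, the carboxylate deprotonates only the pyrone OH (pKa about 5, the phenol stays neutral), kinetic O-allylation is reversible and funnels to C3, and the ligand pocket differentiates the faces of the flat unsymmetrical pyronate so that the quaternary centre (future C5) forms as S, the closest known reactions being palladium-catalysed C3 mono- and diallylation of 4-hydroxy-2-pyrones and asymmetric allylation of cyclic β-keto esters and acylphloroglucinols with this ligand family; the carboxylate is then methylated by SN2 under KHCO3, which is too weak a base to touch the phenol.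

Step 7 (key step)
Reactants: 15 pyrandione ester (3S)
Product: 17 (1S,5S)-4-hydroxy-3-(3-hydroxybenzoyl)-8,8-dimethyl-7-methylidene-1,5-bis(3-methylbut-2-enyl)bicyclo[3.3.1]non-3-ene-2,9-dione, via ring-B keto ester 16 (not isolated)
Conditions: KN(SiMe3)2 (3.3 equiv), 18-crown-6 (3.3 equiv), THF (0.01 M), −78 °C to rt, then 40 °C; 1 M HCl
Reagents that add atoms: none
Why: Proposed new method: a tandem acyl-transfer Dieckmann/Claisen double ring closure in which the crown-separated potassium ester enolate at C1 attacks the activated enol-lactone carbonyl C9 through a six-membered open, dipole-opposed transition state (ring B), the pyranone opens and releases exactly the aroyl-stabilised C3 enolate, held axial on C5, which attacks the now 1,3-diaxial C2 ester (ring A), and the product is drained as its very stable trione enolate; C1 is set by C5 because only the cis isomer of 16 can bridge, and the closest known reactions are the Dieckmann closure that ends known endo type B syntheses, the biomimetic Claisen cyclisation of 3,5,7-triketo esters to acylphloroglucinols and carbanion opening of enol lactones.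

Step 8
Reactants: 18 6-methylhept-5-en-2-one
Product: 20 6-methylhept-5-en-1-yne, via enol phosphate 19 (not isolated)
Conditions: LiN(iPr)2 (1.05 equiv), THF, −78 °C; ClP(O)(OEt)2; LiN(iPr)2 (2.3 equiv), −78 °C to rt; H2O
Reagents that add atoms: none
Why: Negishi conversion of a methyl ketone into a terminal alkyne, by kinetic enolate trapping as enol phosphate 19 followed by base-induced elimination.

Step 9
Reactants: 20 6-methylhept-5-en-1-yne
Product: 22 (1E)-1-iodo-2,6-dimethylhepta-1,5-diene, via alkenylalane 21 (not isolated)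
Conditions: AlMe3 (2 equiv), Cp2ZrCl2 (0.2 equiv), CH2Cl2, 0 °C to rt; I2, THF, −30 °C
Reagents that add atoms: trimethylaluminium, C[Al](C)C; iodine, [I][I]
Why: Negishi zirconium-catalysed carboalumination adds Me and Al syn across the terminal alkyne to give only the (E)-alkenylalane 21, and iodinolysis retains the geometry, which fixes the 2′E alkene of the geranyl chain.

Step 10
Reactants: 17 7-methylidene bicycle (1S,5S); 22 (1E)-1-iodo-2,6-dimethylhepta-1,5-diene
Product: 24 (1S,5S,7S)-7-[(2E)-3,7-dimethylocta-2,6-dienyl]-4-hydroxy-3-(3-hydroxybenzoyl)-8,8-dimethyl-1,5-bis(3-methylbut-2-enyl)bicyclo[3.3.1]non-3-ene-2,9-dione (target), via tris-boryl adduct 23 (not isolated)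
Conditions: 9-BBN-H (3.3 equiv), THF, 0 °C to rt; then 22 (1.3 equiv), PdCl2(dppf)·CH2Cl2 (5 mol %), aq NaOH (3 M), THF–DMF, 50 °C; aq citric acid
Reagents that add atoms: none
Why: Chemoselective hydroboration followed by B-alkyl Suzuki–Miyaura coupling, in which 9-BBN-H first masks the enol and phenol as B–O derivatives, then adds only to the 1,1-disubstituted C7=CH2 (about 10^4 times faster than to prenyl alkenes) from the open exo face because ring A roofs the endo face (compare camphene), placing H exo and CH2–B endo and so setting C7 as S; the coupling keeps the E geometry of 22 and the aqueous base frees both OH groups.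

**Where each stereoelement is set.** C5 is set in step 6 and no bond at C5 is broken afterwards. C1 is set in step 7, C7 in step 10, and the 2′E alkene in step 9.

## Compound list
1 | diethyl 2-(propan-2-ylidene)propanedioate | CCOC(=O)C(=C(C)C)C(=O)OCC | starting material
2 | 2-(propan-2-ylidene)propane-1,3-diol | CC(C)=C(CO)CO | intermediate
3 | trimethyl orthoacetate | COC(C)(OC)OC | starting material
4 | 2-[(1-methoxyethenyl)oxymethyl]-3-methylbut-2-en-1-ol (ketene acetal) | C=C(OC)OCC(CO)=C(C)C | intermediate
5 | methyl 4-(hydroxymethyl)-3,3-dimethylpent-4-enoate | COC(=O)CC(C)(C)C(=C)CO | intermediate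
6 | 4,4-dimethyl-5-methylideneoxan-2-one | C=C1COC(=O)CC1(C)C | intermediate
7 | prenyl bromide | CC(C)=CCBr | starting material
8 | 4,4-dimethyl-5-methylidene-3-(3-methylbut-2-enyl)oxan-2-one (racemic) | C=C1COC(=O)C(CC=C(C)C)C1(C)C | intermediate
9 | methyl acetoacetate | COC(=O)CC(C)=O | starting material
10 | methyl 2-acetyl-5-methylhex-4-enoate (racemic) | COC(=O)C(CC=C(C)C)C(C)=O | intermediate
11 | methyl 3-hydroxybenzoate | COC(=O)c1cccc(O)c1 | starting material
12 | methyl 5-(3-hydroxyphenyl)-2-(3-methylbut-2-enyl)-3,5-dioxopentanoate | COC(=O)C(CC=C(C)C)C(=O)CC(=O)c1cccc(O)c1 | intermediate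
13 | 4-hydroxy-6-(3-hydroxyphenyl)-3-(3-methylbut-2-enyl)-2H-pyran-2-one | CC(C)=CCC1=C(O)C=C(c2cccc(O)c2)OC1=O | intermediate
14 | 4-{[(3S)-6-(3-hydroxyphenyl)-3-(3-methylbut-2-enyl)-2,4-dioxo-3,4-dihydro-2H-pyran-3-yl]methyl}-3,3-dimethyl-2-(3-methylbut-2-enyl)pent-4-enoic acid (α-epimers) | OC(=O)C(CC=C(C)C)C(C)(C)C(=C)C[C@]1(CC=C(C)C)C(=O)OC(c2cccc(O)c2)=CC1=O | intermediate
15 | methyl ester of 14 (α-epimers, pyranone C3 = S) | COC(=O)C(CC=C(C)C)C(C)(C)C(=C)C[C@]1(CC=C(C)C)C(=O)OC(c2cccc(O)c2)=CC1=O | intermediate
16 | methyl (1S,3S)-3-[3-(3-hydroxyphenyl)-3-oxopropanoyl]-6,6-dimethyl-5-methylidene-1,3-bis(3-methylbut-2-enyl)-2-oxocyclohexane-1-carboxylate (ester and diketone arm cis) | C=C1C[C@@](CC=C(C)C)(C(=O)CC(=O)c2cccc(O)c2)C(=O)[C@@](CC=C(C)C)(C(=O)OC)C1(C)C | intermediate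
17 | (1S,5S)-4-hydroxy-3-(3-hydroxybenzoyl)-8,8-dimethyl-7-methylidene-1,5-bis(3-methylbut-2-enyl)bicyclo[3.3.1]non-3-ene-2,9-dione | C=C1C[C@]2(CC=C(C)C)C(=O)[C@@](CC=C(C)C)(C(=O)C(C(=O)c3cccc(O)c3)=C2O)C1(C)C | intermediate
18 | 6-methylhept-5-en-2-one | CC(=O)CCC=C(C)C | starting material
19 | diethyl 6-methylhepta-1,5-dien-2-yl phosphate | C=C(CCC=C(C)C)OP(=O)(OCC)OCC | intermediate
20 | 6-methylhept-5-en-1-yne | C#CCCC=C(C)C | intermediate
21 | [(1E)-2,6-dimethylhepta-1,5-dienyl]dimethylaluminium | C[Al](C)/C=C(\C)CCC=C(C)C | intermediate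
22 | (1E)-1-iodo-2,6-dimethylhepta-1,5-diene | I/C=C(\C)CCC=C(C)C | intermediate
23 | 7-endo-(9-BBN-methyl) adduct of 17 with enol O and phenol O also carrying 9-BBN | B1(C2CCCC1CCC2)C[C@H]3C[C@]4(CC=C(C)C)C(=O)[C@@](CC=C(C)C)(C(=O)C(C(=O)c5cccc(OB6C7CCCC6CCC7)c5)=C4OB8C9CCCC8CCC9)C3(C)C | intermediate
24 | (1S,5S,7S)-7-[(2E)-3,7-dimethylocta-2,6-dienyl]-4-hydroxy-3-(3-hydroxybenzoyl)-8,8-dimethyl-1,5-bis(3-methylbut-2-enyl)bicyclo[3.3.1]non-3-ene-2,9-dione | CC(C)=CCC/C(C)=C/C[C@H]1C[C@]2(CC=C(C)C)C(=O)[C@@](CC=C(C)C)(C(=O)C(C(=O)c3cccc(O)c3)=C2O)C1(C)C | target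

## Step count
Total steps: 10. The longest linear sequence is 6 steps (1, 2, 3, 6, 7, 10).

## The three steps most likely to fail

**Step 7.**
- The C1–H is hindered and may deprotonate slowly.
- Only the cis isomer of 16 can close ring A, and the trans isomer has no easy way back.
- The free phenoxide can take part in intermolecular acyl transfer.

The fallback sets out from 15 and comes back at 17.
- The ester is trapped under internal-quench conditions (LiN(iPr)2 with Me3SiCl, THF, −95 °C) as the bis-silylated ketene acetal F1, in which the phenol is silylated too.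
- Me3SiOTf (20 mol %, CH2Cl2, −78 °C) then activates the enol-lactone carbonyl for a Mukaiyama-type C-acylation through an open antiperiplanar transition state.
- Aqueous work-up gives 16, which is now isolated and freed of any trans isomer.
- Ring A is closed separately with KOtBu in THF (Dieckmann condensation) to give 17.

**Step 6.**
- The enantioselectivity on a pyronate nucleophile is unproven.
- O-allylation may persist instead of funnelling to carbon.
- Zerovalent palladium may re-ionise the C5–allyl bond of the product, since the pyronate is a good leaving group, and this would erode the ee.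

The fallback sets out from 8 and 13 and comes back at 15.
- Lactone 8 is opened with catalytic NaOMe in MeOH at 0 °C, neutralised cold, and used at once as the hydroxy ester F2.
- A Mitsunobu reaction (PPh3, DIAD, THF, 0 °C) with 13 alkylates the far more acidic pyrone 4-OH to give the 4-allyloxy-2-pyrone F3.
- An enantioselective [3,3] Claisen rearrangement follows, catalysed by a C2-symmetric chiral guanidinium tetrakis[3,5-bis(trifluoromethyl)phenyl]borate hydrogen-bond donor (20 mol %, 40 °C). This catalysis is established for cyclic O-allyl β-keto esters.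
- The rearrangement moves the allyl unit to C3 and gives 15. Both allyl termini are CH2, so the constitution is unchanged.

**Step 10.**
- The free trione may form a persistent boron chelate or bind palladium.
- The alkene lies next to CMe2 and is hindered.
- Transmetalation of the endo, β-branched borane may be slow.

The fallback sets out from 17 and comes back at 24.
- The acidic enol alone is methylated with Me3SiCHN2 to give the methyl enol ether F4 (drawn as the 4-O-methyl isomer).
- 9-BBN-H (2.2 equiv) gives the endo borane F5.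
- Coupling with 22 on this neutral substrate gives the O-methyl ether F6.
- LiCl in DMSO at 120 °C cleaves the vinylogous ester by SN2 at methyl to give 24.

## Further compounds
F1 | step 7 | bis(trimethylsilyl) derivative of 15 (methyl trimethylsilyl ketene acetal, aryl silyl ether) | COC(O[Si](C)(C)C)=C(CC=C(C)C)C(C)(C)C(=C)C[C@]1(CC=C(C)C)C(=O)OC(c2cccc(O[Si](C)(C)C)c2)=CC1=O
F2 | step 6 | methyl 4-(hydroxymethyl)-3,3-dimethyl-2-(3-methylbut-2-enyl)pent-4-enoate (racemic) | COC(=O)C(CC=C(C)C)C(C)(C)C(=C)CO
F3 | step 6 | methyl 4-({[6-(3-hydroxyphenyl)-3-(3-methylbut-2-enyl)-2-oxo-2H-pyran-4-yl]oxy}methyl)-3,3-dimethyl-2-(3-methylbut-2-enyl)pent-4-enoate | COC(=O)C(CC=C(C)C)C(C)(C)C(=C)COC1=C(CC=C(C)C)C(=O)OC(c2cccc(O)c2)=C1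
F4 | step 10 | (1S,5S)-3-(3-hydroxybenzoyl)-4-methoxy-8,8-dimethyl-7-methylidene-1,5-bis(3-methylbut-2-enyl)bicyclo[3.3.1]non-3-ene-2,9-dione | C=C1C[C@]2(CC=C(C)C)C(=O)[C@@](CC=C(C)C)(C(=O)C(C(=O)c3cccc(O)c3)=C2OC)C1(C)C
F5 | step 10 | 7-endo-(9-BBN-methyl) adduct of F4 with the phenol O carrying 9-BBN | B1(C2CCCC1CCC2)C[C@H]3C[C@]4(CC=C(C)C)C(=O)[C@@](CC=C(C)C)(C(=O)C(C(=O)c5cccc(OB6C7CCCC6CCC7)c5)=C4OC)C3(C)C
F6 | step 10 | 4-O-methyl ether of 24 | CC(C)=CCC/C(C)=C/C[C@H]1C[C@]2(CC=C(C)C)C(=O)[C@@](CC=C(C)C)(C(=O)C(C(=O)c3cccc(O)c3)=C2OC)C1(C)C
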